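**Retrosynthetic overview**

- The target is reached last by bromination of ring A at C4 and C6, ortho and para to the phenol OH, after O-demethylation of 1,5-dibromo-2-(2,4-dibromophenoxy)-3-methoxybenzene.
- Ring B of that diaryl ether (C1' on the ether oxygen, Br on C2' and C4', H on C3', C5', C6') carries the 1,3-dibromo array of C3–C6 of 3,5-dibromo-2-pyrone, with the oxygenated carbon beside a brominated one. It is made by [4+2] cycloaddition and CO2 loss between that pyrone and 2,4-dibromo-6-methoxyphenyl ethynyl ether, which supplies C1' and C6' (new bonds C1'–C2' and C5'–C6').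
- The ynol ether comes from the aryl vinyl ether by Br2 addition and two dehydrobrominations (no organolithium, so the aryl bromides survive), the vinyl ether from 2,4-dibromo-6-methoxyphenol, and that from 4-bromo-2-methoxyphenol; the dibromopyrone comes from coumalic acid.
- Ring A is an arene from the start. Its bromines at C3 and C5 (ortho/para to the bridging oxygen) are placed on the free phenol before the ether exists, because afterwards C3 would have to compete with C6' of ring B. Ring B is the only ring formed.

Key step: step 6

Remark: in steps 5 and 8 two bromine atoms enter in one flask in an order that is not fixed (both orders converge), so the monobrominated species are not numbered as separate compounds.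

**Route**

Step 1
Reactants: 1 4-bromo-2-methoxyphenol
Product: 2 2,4-dibromo-6-methoxyphenol
Conditions: NBS (1.05 equiv), i-Pr2NH (10 mol %), CH2Cl2, 0 °C → rt
Reagents that add atoms: N-bromosuccinimide, O=C1CCC(=O)N1Br
Why: Amine-mediated ortho-bromination of a phenol (electrophilic aromatic substitution); with the para position blocked, bromine should be delivered to C6 next to the OH and not to the position para to OMe.

Step 2
Reactants: 2 2,4-dibromo-6-methoxyphenol; 3 2,4,6-trivinylcyclotriboroxane–pyridine complex
Product: 4 1,5-dibromo-2-(ethenyloxy)-3-methoxybenzene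
Conditions: 3 (0.7 equiv), Cu(OAc)2 (1.0 equiv), pyridine (10 equiv), CH2Cl2, air, rt
Reagents that add atoms: none
Why: Chan–Lam–Evans oxidative O-vinylation of a phenol with a vinylboron reagent, mediated by Cu(OAc)2 that air returns to the divalent state; 2,6-dihalogenated phenols are competent partners in this coupling type and aryl bromides are untouched at room temperature.

Step 3
Reactants: 4 1,5-dibromo-2-(ethenyloxy)-3-methoxybenzene
Product: 6 1,5-dibromo-2-[(Z)-2-bromoethenyloxy]-3-methoxybenzene, via 1,2-dibromoethyl ether 5 (not isolated)
Conditions: Br2 (1.0 equiv), CH2Cl2, −78 °C; then DBU (1.3 equiv), −78 °C → rt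
Reagents that add atoms: bromine, BrBr
Why: Electrophilic addition of Br2 to the enol ether double bond (far faster than substitution on the dibrominated ring) followed by amine-induced dehydrobromination with loss of the labile α-bromide, the classical route to 2-bromovinyl ethers; the Z isomer is expected to prevail, and any E isomer or 1-bromovinyl regioisomer leads to the same alkyne in step 4.

Step 4
Reactants: 6 1,5-dibromo-2-[(Z)-2-bromoethenyloxy]-3-methoxybenzene
Product: 7 1,5-dibromo-2-(ethynyloxy)-3-methoxybenzene
Conditions: t-BuOK (1.3 equiv), THF, −20 → 0 °C; cold pH 7 work-up, solution used at once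
Reagents that add atoms: none
Why: Base-induced dehydrobromination of a 2-bromovinyl ether (anti-periplanar E2 in the Z isomer, bromide and not aryloxide as leaving group), the classical preparation of aryloxyacetylenes; an alkoxide base neither exchanges nor metallates the aryl bromides.

Step 5
Reactants: 8 coumalic acid
Product: 9 3,5-dibromo-2H-pyran-2-one
Conditions: NBS (2.4 equiv), LiOAc (0.2 equiv), MeCN/H2O (9:1), rt
Reagents that add atoms: N-bromosuccinimide, O=C1CCC(=O)N1Br
Why: Known Hunsdiecker-type bromodecarboxylation of the β-oxy acrylic acid unit (ipso bromination at C5 with loss of CO2) combined with electrophilic bromination at C3, the two nucleophilic positions of the pyrone.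

Step 6
Reactants: 7 1,5-dibromo-2-(ethynyloxy)-3-methoxybenzene; 9 3,5-dibromo-2H-pyran-2-one
Product: 11 1,5-dibromo-2-(2,4-dibromophenoxy)-3-methoxybenzene, via bridged bicyclic lactone 10 (not isolated)
Conditions: 9 (1.5 equiv), BHT (5 mol %), PhMe, 110 °C, sealed tube; 7 added slowly as a PhMe solution
Reagents that add atoms: none
Why: Proposed new method: the electron-poor diene C3=C4–C5=C6 of pyrone 9 and the electron-rich alkyne of 7 should combine in a concerted but asynchronous inverse-demand [4+2] cycloaddition (C6–CH bond leading) to the 2-oxabicyclo[2.2.2]octadienone 10, which should lose CO2 by retro-[4+2] at the reaction temperature and give the benzene ring without any oxidant. The closest known reaction type is the Diels–Alder/decarboxylation benzannulation of 2-pyrones with alkynes, together with the cycloadditions of 3,5-dibromo-2-pyrone with enol ethers; an aryl ynol ether has not been shown as the 2π partner. Ring B is closed by an intermolecular [4+2] annulation that forms C1'–C2' and C5'–C6' (six-membered carbocycle, aromatised by CO2 extrusion), and the two bridgehead stereocentres of 10 vanish on aromatisation, so no stereocontrol is needed. The step needs regiocontrol: pyrone C6, the vinylogous acyl terminus and electrophilic end of the diene, should take the nucleophilic terminal CH of the ynol ether, so that the oxygen-bearing alkyne carbon bonds to C3–Br and the bromines end at C2' and C4', the orientation that enol ethers follow with this pyrone. It also needs the alkyne oxidation level, since an enol ether adduct could aromatise only by expelling the aryloxide, and the twisted, doubly ortho-substituted aryloxy group of 7 should keep the oxygen lone pair on the alkyne.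

Step 7
Reactants: 11 1,5-dibromo-2-(2,4-dibromophenoxy)-3-methoxybenzene
Product: 13 3,5-dibromo-2-(2,4-dibromophenoxy)phenol, via aryloxydibromoborane 12 (not isolated)
Conditions: BBr3 (1.5 equiv), CH2Cl2, −78 °C → rt; then H2O
Reagents that add atoms: none
Why: BBr3 cleavage of an aryl methyl ether (O–B complexation, bromide attack at methyl, hydrolysis of the aryloxyborane); the diaryl ether and the aryl bromides are inert to it.

Step 8
Reactants: 13 3,5-dibromo-2-(2,4-dibromophenoxy)phenol
Product: 14 3,4,5,6-tetrabromo-2-(2,4-dibromophenoxy)phenol
Conditions: Br2 (2.2 equiv), AcOH, rt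
Reagents that add atoms: bromine, BrBr
Why: Electrophilic aromatic bromination of a phenol at its only free positions, C4 (para) and C6 (ortho) to the OH; ring B carries two bromines and no hydroxyl and should not react without a Lewis acid.

**Compound list**

1 | 4-bromo-2-methoxyphenol | COc1cc(Br)ccc1O | starting material
2 | 2,4-dibromo-6-methoxyphenol | COc1cc(Br)cc(Br)c1O | intermediate
3 | 2,4,6-trivinylcyclotriboroxane–pyridine complex | C=CB1OB(C=C)OB(C=C)O1.c1ccncc1 | starting material
4 | 1,5-dibromo-2-(ethenyloxy)-3-methoxybenzene | COc1cc(Br)cc(Br)c1OC=C | intermediate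
5 | 1,5-dibromo-2-(1,2-dibromoethoxy)-3-methoxybenzene (racemic, not isolated) | COc1cc(Br)cc(Br)c1OC(Br)CBr | intermediate
6 | 1,5-dibromo-2-[(Z)-2-bromoethenyloxy]-3-methoxybenzene | COc1cc(Br)cc(Br)c1O/C=C\Br | intermediate
7 | 1,5-dibromo-2-(ethynyloxy)-3-methoxybenzene | COc1cc(Br)cc(Br)c1OC#C | intermediate
8 | coumalic acid (2-oxo-2H-pyran-5-carboxylic acid) | O=C1C=CC(C(=O)O)=CO1 | starting material
9 | 3,5-dibromo-2H-pyran-2-one | O=C1OC=C(Br)C=C1Br | intermediate
10 | 4,7-dibromo-5-(2,4-dibromo-6-methoxyphenoxy)-2-oxabicyclo[2.2.2]octa-5,7-dien-3-one (racemic, not isolated) | O=C1OC2C(Br)=CC1(Br)C(Oc1c(Br)cc(Br)cc1OC)=C2 | intermediate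
11 | 1,5-dibromo-2-(2,4-dibromophenoxy)-3-methoxybenzene | COc1cc(Br)cc(Br)c1Oc1ccc(Br)cc1Br | intermediate
12 | dibromo[3,5-dibromo-2-(2,4-dibromophenoxy)phenoxy]borane (not isolated) | BrB(Br)Oc1cc(Br)cc(Br)c1Oc1ccc(Br)cc1Br | intermediate
13 | 3,5-dibromo-2-(2,4-dibromophenoxy)phenol | Oc1cc(Br)cc(Br)c1Oc1ccc(Br)cc1Br | intermediate
14 | 3,4,5,6-tetrabromo-2-(2,4-dibromophenoxy)phenol | Oc1c(Br)c(Br)c(Br)c(Br)c1Oc1ccc(Br)cc1Br | target

**Step count and risks**

Total step count: 8. Longest linear sequence: 7 steps (steps 1, 2, 3, 4, 6, 7, 8, from 4-bromo-2-methoxyphenol).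

Steps most likely to fail:

Step 6. Thermal oligomerisation of the ynol ether may outrun the cycloaddition, or the two partners may combine in the opposite orientation and place the ether oxygen between two unsubstituted carbons. The fallback attaches ring B by known chemistry and sets out from phenol 2. Nucleophilic aromatic substitution on 4-bromo-1-fluoro-2-nitrobenzene (K2CO3, DMF, 80 °C) should give 1,5-dibromo-2-(4-bromo-2-nitrophenoxy)-3-methoxybenzene F1. Reduction of the nitro group (Fe, NH4Cl, EtOH/H2O, 70 °C) should give 5-bromo-2-(2,4-dibromo-6-methoxyphenoxy)aniline F2. Sandmeyer bromination (t-BuONO, CuBr2, MeCN, 0 → 60 °C) then comes back to the route at 11.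

Step 4. The terminal ynol ether may be lost by alkoxide addition or oligomerisation during work-up and concentration, and an E isomer may eliminate only slowly. The fallback sets out from 6 and stores the alkyne in a silyl-capped form. Treatment with KN(SiMe3)2 (2.2 equiv, THF, −78 °C) and trapping of the acetylide with i-Pr3SiCl should give [(2,4-dibromo-6-methoxyphenoxy)ethynyl]tri(propan-2-yl)silane F3, which can be purified and kept. Bu4NF (THF, 0 °C) releases the terminal alkyne just before the cycloaddition, and the route is rejoined at 7.

Step 2. Transmetallation and C–O bond formation at copper may stall because of the two ortho substituents and the weakly nucleophilic phenoxide. The fallback sets out from 2 and replaces the oxidative coupling by alkylation and elimination. Reaction with excess 1,2-dibromoethane (K2CO3, MeCN, reflux) should give 1,5-dibromo-2-(2-bromoethoxy)-3-methoxybenzene F4. E2 elimination with t-BuOK in THF then returns to the route at 4.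

**Further compounds**

F1 | step 6 | 1,5-dibromo-2-(4-bromo-2-nitrophenoxy)-3-methoxybenzene | COc1cc(Br)cc(Br)c1Oc1ccc(Br)cc1[N+](=O)[O-]
F2 | step 6 | 5-bromo-2-(2,4-dibromo-6-methoxyphenoxy)aniline | COc1cc(Br)cc(Br)c1Oc1ccc(Br)cc1N
F3 | step 4 | [(2,4-dibromo-6-methoxyphenoxy)ethynyl]tri(propan-2-yl)silane | COc1cc(Br)cc(Br)c1OC#C[Si](C(C)C)(C(C)C)C(C)C
F4 | step 2 | 1,5-dibromo-2-(2-bromoethoxy)-3-methoxybenzene | COc1cc(Br)cc(Br)c1OCCBr
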